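**Retrosynthetic overview**
1. The target 21 is (13S)-3β,7α-diacetoxylabd-8(17)-en-15-oic acid (5α-H, 9α-H, 10β-CH3). The acetates come from diol acid 19; the 7α-OH/8(17)-ene pair comes from the 7α,8α-epoxide 17 of labd-7-ene 16; the C11–C12 bond comes from a 9-BBN/alkyl–alkyl Suzuki–Miyaura union of drima-7,9(11)-dien-3β-ol 12 with bromo ester 14 (C12–C16).
2. Diene 12 comes from Peterson methylenation of the C9 ketone of bicycle 10. Ring A of 10 is closed at the C3–C4 bond of monocyclic aldehyde 8 by cobalt-hydride hydrogen-atom transfer and chromium-mediated addition to the aldehyde (reductive alkene–aldehyde cyclisation).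
3. Enabling feature: in ring A the carbinol carbon C3 is bonded to the quaternary gem-dimethyl carbon C4, which hangs on ring-fusion carbon C5. C4 with C18 and C19 is therefore a latent isopropenyl group on C5, and C3 a latent aldehyde at the end of the C1–C2 arm on C10. Ring B then carries isopropenyl (C5) and methyl (C17 on C8) 1,4 to each other beside a carbonyl (C9), which is the pattern of (R)-carvone.
4. Aldehyde 8 comes from (R)-carvone 1 by two α′-alkylations at the future C10 (CH3I gives C20, allyl bromide gives C1–C3) and anti-Markovnikov oxidation of the allyl group.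
5. Ring order: ring B is taken from carvone, ring A is closed in step 5. Stereocontrol is relayed C5 (carvone) → C10 → C3 → C9 → C7; C13 comes from (R)-β-methyl-γ-butyrolactone 13.

Key step: step 5

Assumption: (R)-4-methyldihydrofuran-2(3H)-one (13) is taken as a purchasable enantiopure building block; its stereocentre becomes C13 without being touched.

**Step 1**
Reactants: 1 (R)-carvone
Product: 3 (5R,6S)-6-methylcarvone, via lithium enolate 2 (not isolated)
Conditions: LiN(i-Pr)2, THF, –78 °C; CH3I, –78 to 0 °C
Reagents that add atoms: iodomethane, CI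
Why: Kinetic deprotonation at the α′ CH2 gives the cross-conjugated enolate, whose alkylation (enolate alkylation) installs the future C20 methyl mainly trans to the isopropenyl group; this centre is planarised again in step 2, so the epimer mixture can be used.

**Step 2**
Reactants: 3 (5R,6S)-6-methylcarvone
Product: 5 (5S,6S)-6-allyl-2,6-dimethyl-5-(prop-1-en-2-yl)cyclohex-2-en-1-one, via lithium enolate 4 (not isolated)
Conditions: LiN(i-Pr)2, THF, –78 °C; allyl bromide, DMPU, –78 °C to rt
Reagents that add atoms: allyl bromide, C=CCBr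
Why: Second kinetic enolate alkylation, in which the electrophile should approach anti to the neighbouring isopropenyl group; this sets the quaternary centre (future C10) with the three-carbon arm trans and the methyl cis to isopropenyl, the usual outcome for 6-alkylcarvones.

**Step 3**
Reactants: 5 (5S,6S)-6-allyl-2,6-dimethyl-5-(prop-1-en-2-yl)cyclohex-2-en-1-one
Product: 7 (5S,6S)-6-(3-hydroxypropyl)-2,6-dimethyl-5-(prop-1-en-2-yl)cyclohex-2-en-1-one, via alkyldisiamylborane 6 (not isolated)
Conditions: Sia2BH (from BH3·THF and 2-methylbut-2-ene), THF, 0 °C; NaBO3·4H2O, H2O, rt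
Reagents that add atoms: sodium perborate, [Na+].[Na+].O[B-]1(O)OO[B-](O)(O)OO1
Why: Hydroboration–oxidation, in which the bulky dialkylborane adds anti-Markovnikov to the monosubstituted allyl alkene much faster than to the 1,1-disubstituted isopropenyl group or the hindered conjugated ketone; perborate avoids the alkaline peroxide that would epoxidise the enone, and no stereocentre is formed.

**Step 4**
Reactants: 7 (5S,6S)-6-(3-hydroxypropyl)-2,6-dimethyl-5-(prop-1-en-2-yl)cyclohex-2-en-1-one
Product: 8 3-[(1S,6S)-1,3-dimethyl-2-oxo-6-(prop-1-en-2-yl)cyclohex-3-en-1-yl]propanal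
Conditions: Dess–Martin periodinane, NaHCO3, CH2Cl2, 0 °C to rt
Reagents that add atoms: none
Why: Dess–Martin oxidation of the primary alcohol to the aldehyde under buffered conditions that leave both alkenes, the enone and the quaternary centre untouched.

**Step 5**
Reactants: 8 3-[(1S,6S)-1,3-dimethyl-2-oxo-6-(prop-1-en-2-yl)cyclohex-3-en-1-yl]propanal
Product: 10 3β-hydroxy-11-nordrim-7-en-9-one, via tertiary alkylchromium 9 (not isolated)
Conditions: Co(salen-tBu4) (divalent cobalt complex of N,N′-bis(3,5-di-tert-butylsalicylidene)ethylenediamine, C32H46CoN2O2, 10 mol %), CrCl3(THF)3 (30 mol %), 1-fluoro-2,4,6-trimethylpyridinium triflate (20 mol %), PhSiH3 (1.5 equiv), THF (0.02 M), rt; 1 M HCl work-up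
Reagents that add atoms: none
Why: The trivalent cobalt hydride formed from the cobalt complex, the N-fluoropyridinium salt and PhSiH3 transfers a hydrogen atom to the CH2 terminus of the isopropenyl group (Markovnikov), the tertiary C4 radical is captured by chromium as alkylchromium 9, and 9 adds to the tethered C3 aldehyde to form the C3–C4 bond, after which the silane silylates the chromium alkoxide and returns both metals to their cycles. The closest known reaction type is the cobalt-hydride/chromium branch-selective reductive coupling of unactivated 1,1-disubstituted alkenes with aliphatic aldehydes, which makes this hindered CH(OH)–C(CH3)2 linkage and is used here within one molecule, as iron-hydride-initiated reductive cyclisations join alkenes to tethered carbonyl groups. Ring A is closed in a 6-exo-trig mode at the carbonyl carbon through a chair built on the C5–C10 bond of ring B, and because the C4 centre on C5 and the C1–C2–C3 arm on C10 are trans (both equatorial) on ring B, only the trans-decalin can result. The one new stereocentre, C3, is set by this chair: the four-centre C4–Cr/C3=O array should lie anti to the C4–C5 bond on the open outer side of ring B, which puts the metal-bound oxygen equatorial and gives the 3β-alcohol, while C4 becomes the gem-dimethyl quaternary carbon and C5 and C10 are carried over unchanged. The step needs chemoselectivity for the isopropenyl group over the C7=C8 enone alkene and for the aldehyde over the C9 ketone; the substrate secures both, since hydrogen-atom transfer is much faster to the electron-rich 1,1-disubstituted alkene, alkylchromium reagents add to aldehydes but not to a hindered conjugated ketone, and C4 cannot reach C7 or C9 in a ring of workable size.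

**Step 6**
Reactants: 10 3β-hydroxy-11-nordrim-7-en-9-one
Product: 12 drima-7,9(11)-dien-3β-ol, via β-hydroxysilane 11 (not isolated)
Conditions: Me3SiCH2Li (3 equiv), THF, –78 to 0 °C; then KOt-Bu, 0 °C to rt
Reagents that add atoms: (trimethylsilyl)methyllithium, [Li]C[Si](C)(C)C
Why: Peterson olefination, in which the small, weakly basic silylmethyl nucleophile adds 1,2 to the hindered C9 ketone (no α-hydrogen on either side) and the potassium alkoxide then loses silanolate by syn-elimination to give the exocyclic C9=C11 alkene regiospecifically; the carbinol configuration of 11 is irrelevant.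

**Step 7**
Reactants: 13 (R)-4-methyldihydrofuran-2(3H)-one
Product: 14 isopropyl (R)-4-bromo-3-methylbutanoate
Conditions: HBr (gas), i-PrOH, 0 to 60 °C
Reagents that add atoms: hydrogen bromide, Br; propan-2-ol, CC(C)O
Why: Acid-mediated lactone opening by bromide at the primary O–CH2 carbon (SN2) with Fischer esterification of the freed acid; the stereocentre (future C13) is not involved.

**Step 8**
Reactants: 12 drima-7,9(11)-dien-3β-ol; 14 isopropyl (R)-4-bromo-3-methylbutanoate
Product: 16 isopropyl (13S)-3β-hydroxylabd-7-en-15-oate, via B-alkyl-9-BBN 15 (not isolated)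
Conditions: 9-BBN (2.5 equiv), THF, rt to 50 °C; then 14, Pd(OAc)2, PCy3, K3PO4·H2O, THF, rt to 40 °C
Reagents that add atoms: none
Why: Hydroboration with 9-BBN puts boron on the terminal C11 of the exocyclic alkene and delivers hydrogen to C9 from the α face, opposite the axial C10 methyl, which sets 9α-H (equatorial side chain); the B-alkyl group is then joined to the primary bromide in an alkyl–alkyl Suzuki–Miyaura coupling under an electron-rich trialkylphosphine palladium catalyst, bringing in C13 unchanged.

**Step 9**
Reactants: 16 isopropyl (13S)-3β-hydroxylabd-7-en-15-oate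
Product: 17 isopropyl (13S)-7α,8α-epoxy-3β-hydroxylabdan-15-oate
Conditions: mCPBA, NaHCO3, CH2Cl2, 0 °C
Reagents that add atoms: mCPBA, OOC(=O)c1cccc(Cl)c1
Why: Prilezhaev epoxidation of the only alkene, expected from the α face because the β face is shielded by the axial C10 methyl, which sets the 7α,8α-epoxide.

**Step 10**
Reactants: 17 isopropyl (13S)-7α,8α-epoxy-3β-hydroxylabdan-15-oate
Product: 18 isopropyl (13S)-3β,7α-dihydroxylabd-8(17)-en-15-oate
Conditions: Al(Oi-Pr)3 (3 equiv), toluene, reflux
Reagents that add atoms: none
Why: Aluminium alkoxide-mediated isomerisation of an epoxide to an allylic alcohol: aluminium binds the epoxide oxygen, the tertiary C8–O bond breaks and a syn proton is taken from the freely rotating C17 methyl through a cyclic transition state, so the C7–O bond and its α configuration are kept; ester exchange with the reagent is degenerate for the isopropyl ester.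

**Step 11**
Reactants: 18 isopropyl (13S)-3β,7α-dihydroxylabd-8(17)-en-15-oate
Product: 19 (13S)-3β,7α-dihydroxylabd-8(17)-en-15-oic acid
Conditions: LiOH·H2O, THF/MeOH/H2O, 50 °C; 1 M HCl to pH 3
Reagents that add atoms: lithium hydroxide, [Li+].[OH-]
Why: Saponification of the unhindered side-chain ester; C13 is β to the carboxyl group and cannot epimerise.

**Step 12**
Reactants: 19 (13S)-3β,7α-dihydroxylabd-8(17)-en-15-oic acid
Product: 21 (13S)-3β,7α-diacetoxylabd-8(17)-en-15-oic acid, via mixed anhydride 20 (not isolated)
Conditions: Ac2O, pyridine, DMAP, rt; aqueous NaHCO3, then acidification to pH 3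
Reagents that add atoms: acetic anhydride, CC(=O)OC(C)=O
Why: Nucleophile-catalysed acetylation of the equatorial 3β and the axial allylic 7α hydroxyl groups with retention at both carbons; the mixed anhydride formed at the carboxyl group is hydrolysed at its acetyl carbonyl in the bicarbonate work-up.

**Compound list**
1 | (R)-(–)-carvone, (5R)-2-methyl-5-(prop-1-en-2-yl)cyclohex-2-en-1-one | CC1=CC[C@@H](C(C)=C)CC1=O | starting material
2 | lithium α′-enolate of 1 (cross-conjugated, C5 unchanged) | CC1=CC[C@@H](C(C)=C)C=C1[O-].[Li+] | intermediate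
3 | (5R,6S)-6-methylcarvone, (5R,6S)-2,6-dimethyl-5-(prop-1-en-2-yl)cyclohex-2-en-1-one (trans; used with its C6 epimer) | CC1=CC[C@@H](C(C)=C)[C@H](C)C1=O | intermediate
4 | lithium enolate of 3 (C6 planar, C5 unchanged) | CC1=CC[C@@H](C(C)=C)C(C)=C1[O-].[Li+] | intermediate
5 | (5S,6S)-6-allyl-2,6-dimethyl-5-(prop-1-en-2-yl)cyclohex-2-en-1-one (allyl trans to isopropenyl) | CC1=CC[C@@H](C(C)=C)[C@](C)(CC=C)C1=O | intermediate
6 | bis(3-methylbutan-2-yl)borane adduct at the terminal carbon of the allyl group of 5 | CC1=CC[C@@H](C(C)=C)[C@](C)(CCCB(C(C)C(C)C)C(C)C(C)C)C1=O | intermediate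
7 | (5S,6S)-6-(3-hydroxypropyl)-2,6-dimethyl-5-(prop-1-en-2-yl)cyclohex-2-en-1-one | CC1=CC[C@@H](C(C)=C)[C@](C)(CCCO)C1=O | intermediate
8 | 3-[(1S,6S)-1,3-dimethyl-2-oxo-6-(prop-1-en-2-yl)cyclohex-3-en-1-yl]propanal | CC1=CC[C@@H](C(C)=C)[C@](C)(CCC=O)C1=O | intermediate
9 | tertiary alkylchromium dichloride at C4 of 8 (2-propyl carbon bound to chromium) | CC1=CC[C@@H](C(C)(C)[Cr](Cl)Cl)[C@](C)(CCC=O)C1=O | intermediate
10 | 3β-hydroxy-11-nordrim-7-en-9-one, (4aS,6S,8aS)-6-hydroxy-2,5,5,8a-tetramethyl-4a,5,6,7,8,8a-hexahydronaphthalen-1(4H)-one (trans-fused) | CC1=CC[C@H]2C(C)(C)[C@@H](O)CC[C@]2(C)C1=O | intermediate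
11 | 11-(trimethylsilyl)drim-7-ene-3β,9β-diol (silylmethyl group α at C9) | CC1=CC[C@H]2C(C)(C)[C@@H](O)CC[C@]2(C)[C@]1(O)C[Si](C)(C)C | intermediate
12 | drima-7,9(11)-dien-3β-ol, (2S,4aS,8aR)-1,1,4a,6-tetramethyl-5-methylidene-1,2,3,4,4a,5,8,8a-octahydronaphthalen-2-ol | CC1=CC[C@H]2C(C)(C)[C@@H](O)CC[C@]2(C)C1=C | intermediate
13 | (R)-4-methyldihydrofuran-2(3H)-one, (R)-β-methyl-γ-butyrolactone | O=C1C[C@@H](C)CO1 | starting material
14 | isopropyl (R)-4-bromo-3-methylbutanoate (same spatial arrangement as 13S of the target; the descriptor changes with the bromine) | BrC[C@H](C)CC(=O)OC(C)C | intermediate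
15 | B-(3β-hydroxydrim-7-en-11-yl)-9-borabicyclo[3.3.1]nonane (9α-H) | CC1=CC[C@H]2C(C)(C)[C@@H](O)CC[C@]2(C)[C@H]1CB1C2CCCC1CCC2 | intermediate
16 | isopropyl (13S)-3β-hydroxylabd-7-en-15-oate (5α-H, 9α-H, 10β-CH3) | CC1=CC[C@H]2C(C)(C)[C@@H](O)CC[C@]2(C)[C@H]1CC[C@H](C)CC(=O)OC(C)C | intermediate
17 | isopropyl (13S)-7α,8α-epoxy-3β-hydroxylabdan-15-oate | C[C@@]12O[C@@H]1C[C@H]3C(C)(C)[C@@H](O)CC[C@]3(C)[C@H]2CC[C@H](C)CC(=O)OC(C)C | intermediate
18 | isopropyl (13S)-3β,7α-dihydroxylabd-8(17)-en-15-oate | C=C1[C@H](O)C[C@H]2C(C)(C)[C@@H](O)CC[C@]2(C)[C@H]1CC[C@H](C)CC(=O)OC(C)C | intermediate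
19 | (13S)-3β,7α-dihydroxylabd-8(17)-en-15-oic acid | C=C1[C@H](O)C[C@H]2C(C)(C)[C@@H](O)CC[C@]2(C)[C@H]1CC[C@H](C)CC(=O)O | intermediate
20 | acetic (13S)-3β,7α-diacetoxylabd-8(17)-en-15-oic anhydride | C=C1[C@H](OC(C)=O)C[C@H]2C(C)(C)[C@@H](OC(C)=O)CC[C@]2(C)[C@H]1CC[C@H](C)CC(=O)OC(C)=O | intermediate
21 | (13S)-3β,7α-diacetoxylabd-8(17)-en-15-oic acid (CNP0169875.1; 3S,5R,7R,9R,10S,13S) | C=C1[C@H](OC(C)=O)C[C@H]2C(C)(C)[C@@H](OC(C)=O)CC[C@]2(C)[C@H]1CC[C@H](C)CC(=O)O | target

**Step count and risks**
Total: 12 steps. Longest linear sequence: 11 steps (steps 1–6 and 8–12, from (R)-carvone).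

Steps most likely to fail:

Step 5. Reversible hydrogen-atom transfer may isomerise the isopropenyl group to the isopropylidene isomer, or the C4 radical may be reduced before chromium captures it, so that ring A does not close; a modest equatorial preference at C3 would add the 3α-epimer. The fallback sets out from 8 and returns at 10. Markovnikov addition of HBr (CH2Cl2, –78 °C) to the isopropenyl group should give 3-[(1S,6R)-6-(2-bromopropan-2-yl)-1,3-dimethyl-2-oxocyclohex-3-en-1-yl]propanal F1. Slow addition of Bu3SnH with AIBN in benzene at 80 °C then generates the same C4 radical by bromine abstraction, without any cobalt hydride. Ring A closes by the known 6-exo radical addition to the aldehyde carbon, and the alkoxy radical is trapped by the stannane to give 10.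

Step 8. Transmetalation of the β-branched, neopentyl-like borane and oxidative addition of the β-branched bromide may both be slow, so that protodeboronation and β-hydride elimination take over. The fallback sets out from 12 and returns at 16. Hydroboration of 12 with 9-BBN and perborate oxidation should give drim-7-ene-3β,11-diol F2. Selective oxidation of the primary alcohol (TEMPO, PhI(OAc)2) gives 3β-hydroxydrim-7-en-11-al F3. A Wittig reaction at –78 °C with the ylide made by NaN(SiMe3)2 from [(2R)-2-methyl-4-oxo-4-(propan-2-yloxy)butyl]triphenylphosphonium bromide F4 (from 14 and PPh3) gives isopropyl (11Z,13R)-3β-hydroxylabda-7,11-dien-15-oate F5 (13R by the priority rules, same spatial arrangement). Diimide (2-nitrobenzenesulfonyl hydrazide, Et3N) then reduces only the disubstituted C11=C12 alkene and gives 16.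

Step 10. Proton loss from C6 or C9 instead of C17, or a Lewis-acid-induced hydride shift to the C7 ketone, may compete. The fallback sets out from 17 and returns at 18 and makes no compound outside the list (F0). Cp2TiCl2 and Mn dust in THF form trivalent titanium Cp2TiCl in the flask, which opens the epoxide homolytically at the tertiary C8–O bond. A second Cp2TiCl traps the C8 radical, and β-hydride elimination from the C17 methyl gives 18; this radical epoxide-to-allylic-alcohol isomerisation is known for trisubstituted epoxides.

**Further compounds**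
F1 | step 5 | 3-[(1S,6R)-6-(2-bromopropan-2-yl)-1,3-dimethyl-2-oxocyclohex-3-en-1-yl]propanal | CC1=CC[C@@H](C(C)(C)Br)[C@](C)(CCC=O)C1=O
F2 | step 8 | drim-7-ene-3β,11-diol | CC1=CC[C@H]2C(C)(C)[C@@H](O)CC[C@]2(C)[C@H]1CO
F3 | step 8 | 3β-hydroxydrim-7-en-11-al | CC1=CC[C@H]2C(C)(C)[C@@H](O)CC[C@]2(C)[C@H]1C=O
F4 | step 8 | [(2R)-2-methyl-4-oxo-4-(propan-2-yloxy)butyl]triphenylphosphonium bromide | [Br-].c1ccccc1[P+](c1ccccc1)(c1ccccc1)C[C@H](C)CC(=O)OC(C)C
F5 | step 8 | isopropyl (11Z,13R)-3β-hydroxylabda-7,11-dien-15-oate | CC1=CC[C@H]2C(C)(C)[C@@H](O)CC[C@]2(C)[C@H]1/C=C\[C@H](C)CC(=O)OC(C)C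
F0 | step 10 | none | none
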